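## Retrosynthetic overview

1. Feature: ring A of the 3,7-dioxabicyclo[3.3.0]octane core is O–C7–C8–C8'–C9' (lignan locants; C7 carries the plain 4-hydroxy-3-methoxyphenyl group). The aryl group on C7, C9 on C8 and C7' on C8' all lie on one face, so the C7 aryl group is endo. The aryl group on C7' is endo too and the dihydrobenzofuran (ring C) is 2,3-cis, so every benzylic centre is contra-thermodynamic.
2. Ring B (O–C7'–C8'–C8–C9) is disconnected first. C7'–H comes from hydride delivery to the convex face of a bicyclic oxocarbenium ion, and C7'–aryl from addition of a benzofuranyllithium to an all-cis 4-formyloxolane.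
3. Key disconnection: bonds C7–C8 and C8'–C9' of ring A are made together by Prins–pinacol ring contraction of a 2-aryl-4-[(Z)-alkenyl]-1,3-dioxolane. This acetal joins silylated vanillin to a diol from (S)-glyceraldehyde acetonide; its single carbinol centre is relayed into C7, C8 and C8' and then becomes the formyl carbon C7'.
4. Ring C comes from a cis-selective, catalyst-controlled carbenoid C–H insertion of an aryl diazoacetate built from 4-bromo-2-methoxyphenol, silylated vanillyl alcohol and dimethyl oxalate.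
5. Order of ring formation: ring A (step 8) and ring C (step 14) in separate branches, then ring B (step 20) after their union.

Key step: step 8

Assumption: for 2-(benzyloxy)aryl diazoacetates the (S)-tert-leucinate catalyst Rh2(S-PTTL)4 is taken to favour the (2R,3S)-cis ester, so the (2S,3R)-cis ester needed here is assigned to Rh2(R-PTTL)4; if the sense proves opposite on this substrate, the other catalyst enantiomer is used and nothing else changes.

Abbreviations:
- TBS = tert-butyldimethylsilyl
- Piv = pivaloyl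
- G = 4-(TBS-oxy)-3-methoxyphenyl
- BF = (2S,3S)-2-G-3-(TBS-oxymethyl)-7-methoxy-2,3-dihydro-1-benzofuran-5-yl
- PTTL = N-phthaloyl-tert-leucinate

## Route

Step 1
Reactants: 1 vanillin
Product: 2 4-(TBS-oxy)-3-methoxybenzaldehyde
Conditions: TBSCl, imidazole, CH2Cl2, rt
Reagents that add atoms: tert-butyldimethylsilyl chloride, CC(C)(C)[Si](C)(C)Cl
Why: Standard O-silylation of a phenol, giving an ether that should survive the organometallic, hydride and cold Lewis acid steps and fall to fluoride at the end.

Step 2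
Reactants: 2 4-(TBS-oxy)-3-methoxybenzaldehyde
Product: 3 G-CH(OMe)2 (dimethyl acetal of 2)
Conditions: HC(OMe)3, p-TsOH·H2O (cat.), MeOH, rt; Et3N quench
Reagents that add atoms: trimethyl orthoformate, COC(OC)OC; methanol, CO
Why: Acid-catalysed acetalisation driven by the orthoester as water scavenger, chosen because the dimethyl acetal exchanges with a diol under much milder acid than the electron-rich aldehyde would need.

Step 3
Reactants: 4 (S)-2,2-dimethyl-1,3-dioxolane-4-carbaldehyde
Product: 5 methyl (Z)-3-[(4R)-2,2-dimethyl-1,3-dioxolan-4-yl]prop-2-enoate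
Conditions: (CF3CH2O)2P(O)CH2CO2Me, KN(SiMe3)2, 18-crown-6, THF, −78 °C
Reagents that add atoms: methyl bis(2,2,2-trifluoroethyl)phosphonoacetate, COC(=O)CP(=O)(OCC(F)(F)F)OCC(F)(F)F
Why: Still–Gennari variant of the Horner–Wadsworth–Emmons olefination, in which fast elimination from the electron-poor phosphonate adduct should give the Z-enoate; the alkoxy stereocentre is untouched (its descriptor changes from S to R only through the ranking of substituents), and any E-isomer is removed here because it would end as the C8 epimer.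

Step 4
Reactants: 5 methyl (Z)-3-[(4R)-2,2-dimethyl-1,3-dioxolan-4-yl]prop-2-enoate
Product: 6 (Z)-3-[(4R)-2,2-dimethyl-1,3-dioxolan-4-yl]prop-2-en-1-ol
Conditions: iBu2AlH, CH2Cl2, −78 °C; aq potassium sodium tartrate
Reagents that add atoms: none
Why: 1,2-Reduction of an enoate by a dialkylaluminium hydride, which should leave the Z-alkene and the acetonide unchanged.

Step 5
Reactants: 6 (Z)-3-[(4R)-2,2-dimethyl-1,3-dioxolan-4-yl]prop-2-en-1-ol
Product: 7 (Z)-3-[(4R)-2,2-dimethyl-1,3-dioxolan-4-yl]prop-2-enyl pivalate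
Conditions: PivCl, Et3N, DMAP (cat.), CH2Cl2, 0 °C
Reagents that add atoms: pivaloyl chloride, CC(C)(C)C(=O)Cl
Why: Acylation of a primary alcohol, the hindered ester being chosen because it tolerates SnCl4, resists the aryllithium of step 17 and can be removed reductively beside silyl ethers.

Step 6
Reactants: 7 (Z)-3-[(4R)-2,2-dimethyl-1,3-dioxolan-4-yl]prop-2-enyl pivalate
Product: 8 (2Z,4R)-4,5-dihydroxypent-2-enyl pivalate
Conditions: AcOH/H2O (4:1), rt to 40 °C
Reagents that add atoms: none
Why: Mild acid hydrolysis of an isopropylidene acetal, under which the pivalate and the Z-alkene should stay in place.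

Step 7
Reactants: 8 (2Z,4R)-4,5-dihydroxypent-2-enyl pivalate; 3 G-CH(OMe)2
Product: 9 (4R)-2-G-4-[(Z)-3-(pivaloyloxy)prop-1-enyl]-1,3-dioxolane (both C2 epimers)
Conditions: PPTS (cat.), CH2Cl2, 5 Å molecular sieves, rt
Reagents that add atoms: none
Why: Transacetalisation driven by uptake of methanol, in which the new acetal carbon forms without control; this does not matter because that carbon becomes planar in step 8.

Step 8
Reactants: 9 (4R)-2-G-4-[(Z)-3-(pivaloyloxy)prop-1-enyl]-1,3-dioxolane
Product: 12 [(2S,3S,4S)-2-G-4-formyloxolan-3-yl]methyl pivalate (all-cis), via oxocarbenium ion 10 (not isolated), via oxan-4-yl cation 11 (not isolated)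
Conditions: SnCl4, CH2Cl2, −78 to −25 °C; cold aq NaHCO3
Reagents that add atoms: none
Why: SnCl4 opens the acetal reversibly at either oxygen, but only cleavage of the bond to the allylic oxygen gives an ion that can react on, the (E)-aryl oxocarbenium ion 10, in which C8 of the Z-alkene bonds to C7 by a 6-endo-trig closure through a chair to give the oxan-4-yl cation 11. The ring bond C7'–C9' next to the charge then shifts to C8' while the stannyloxy group on C7' becomes the carbonyl group, so that ring A (O–C7–C8–C8'–C9') is closed by ring contraction of the oxane and C7' is left outside it as the formyl carbon; the sequence is the Prins–pinacol rearrangement of 4-alkenyl-1,3-dioxolanes, a known way to 3-acyl- and 3-formyloxolanes. C7 is controlled by the E geometry of the cation (aryl equatorial), C8 by the Z geometry of the alkene (CH2OPiv axial and therefore cis to the aryl group), and C8' by the shift itself, because C9' can bond only to the face of the cation on which it already lies, which turns the formyl group to the face of the other two substituents. The absolute sense is controlled by the (R)-carbinol carbon, which must place its hydrogen and not its oxygen in the axial site 1,3 to the axial CH2OPiv group, so that only one of the two chairs remains. The step needs regioselectivity (bond at C8, charge on C8'), secured because bonding through C8' would be a 5-endo closure at the oxocarbenium carbon and the ion from opening at the other oxygen has only four-membered or 5-endo closures open to it, and it needs the shift to outrun capture of the cation, which is helped because the pivalate lies on the face of C8' opposite to the migrating bond, so that any bridging by its carbonyl oxygen is reversible and is displaced by the shift. Low temperature and the cold basic quench should keep the acid-labile endo C7–O bond and the formyl-bearing centre C8' from equilibrating.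

Step 9
Reactants: 2 4-(TBS-oxy)-3-methoxybenzaldehyde
Product: 13 G-CH2OH (4-(TBS-oxy)-3-methoxybenzyl alcohol)
Conditions: NaBH4, MeOH, 0 °C
Reagents that add atoms: none
Why: Borohydride reduction of an aromatic aldehyde, fast enough at 0 °C that the aryl silyl ether should not be methanolysed.

Step 10
Reactants: 14 4-bromo-2-methoxyphenol
Product: 15 4-bromo-2-iodo-6-methoxyphenol
Conditions: N-iodosuccinimide, p-TsOH·H2O (cat.), MeCN, rt, dark
Reagents that add atoms: N-iodosuccinimide, O=C1CCC(=O)N1I
Why: Electrophilic aromatic iodination directed by the hydroxyl group to its only free ortho position, the para position being blocked by bromine.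

Step 11
Reactants: 15 4-bromo-2-iodo-6-methoxyphenol; 13 G-CH2OH
Product: 16 5-bromo-1-iodo-3-methoxy-2-(G-methoxy)benzene
Conditions: PPh3, DIAD, THF, 0 °C to rt
Reagents that add atoms: none
Why: Mitsunobu etherification of an acidic halophenol with a primary benzylic alcohol, used because its neutral conditions avoid both the unstable 4-silyloxybenzyl halide and the carbonate bases that strip aryl silyl ethers.

Step 12
Reactants: 16 5-bromo-1-iodo-3-methoxy-2-(G-methoxy)benzene
Product: 18 methyl 2-[5-bromo-3-methoxy-2-(G-methoxy)phenyl]-2-oxoacetate, via arylmagnesium chloride 17 (not isolated)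
Conditions: iPrMgCl·LiCl, THF, −30 °C; then added to (CO2Me)2 (excess), THF, −78 °C; aq NH4Cl
Reagents that add atoms: dimethyl oxalate, COC(=O)C(=O)OC
Why: Halogen–magnesium exchange is much faster at the carbon–iodine than at the carbon–bromine bond, and acylation of the aryl Grignard reagent with excess oxalate at low temperature should stop at the keto ester because the tetrahedral adduct persists until the quench.

Step 13
Reactants: 18 methyl 2-[5-bromo-3-methoxy-2-(G-methoxy)phenyl]-2-oxoacetate
Product: 20 methyl 2-[5-bromo-3-methoxy-2-(G-methoxy)phenyl]-2-diazoacetate, via tosylhydrazone 19 (not isolated)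
Conditions: TsNHNH2, MeOH, 60 °C; evaporate; DBU, CH2Cl2, rt
Reagents that add atoms: p-toluenesulfonyl hydrazide, Cc1ccc(cc1)S(=O)(=O)NN
Why: Hydrazone formation followed by base-induced loss of sulfinate (Bamford–Stevens type) is a standard route from aryl glyoxylates to aryl diazoacetates.

Step 14
Reactants: 20 methyl 2-[5-bromo-3-methoxy-2-(G-methoxy)phenyl]-2-diazoacetate
Product: 21 methyl (2S,3R)-5-bromo-2-G-7-methoxy-2,3-dihydro-1-benzofuran-3-carboxylate (2,3-cis)
Conditions: Rh2(R-PTTL)4 (1 mol %), toluene, −78 °C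
Reagents that add atoms: none
Why: Intramolecular 1,5-C–H insertion of a dirhodium carbenoid from an aryl diazoacetate into the activated benzylic ether C–H bond closes ring C in one concerted event, in which the phthaloyl-tert-leucinate ligand sphere sets C2 and C3 cis to each other and in the absolute sense stated in the assumption; any minor enantiomer is shed as a diastereomer after step 17.

Step 15
Reactants: 21 methyl (2S,3R)-5-bromo-2-G-7-methoxy-2,3-dihydro-1-benzofuran-3-carboxylate
Product: 22 [(2S,3S)-5-bromo-2-G-7-methoxy-2,3-dihydro-1-benzofuran-3-yl]methanol (2,3-cis)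
Conditions: iBu2AlH, CH2Cl2, −78 to −40 °C; aq potassium sodium tartrate
Reagents that add atoms: none
Why: Non-basic hydride reduction of the ester at low temperature should remove the acidifying carbonyl group before C3 can epimerise to the trans series, the change of the C3 descriptor being a ranking effect only.

Step 16
Reactants: 22 [(2S,3S)-5-bromo-2-G-7-methoxy-2,3-dihydro-1-benzofuran-3-yl]methanol
Product: 23 BF-Br ((2S,3S)-5-bromo-2-G-3-(TBS-oxymethyl)-7-methoxy-2,3-dihydro-1-benzofuran)
Conditions: TBSCl, imidazole, CH2Cl2, rt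
Reagents that add atoms: tert-butyldimethylsilyl chloride, CC(C)(C)[Si](C)(C)Cl
Why: O-Silylation of the primary alcohol, so that all three hydroxyl groups to be freed at the end carry the same fluoride-labile group.

Step 17
Reactants: 23 BF-Br; 12 [(2S,3S,4S)-2-G-4-formyloxolan-3-yl]methyl pivalate
Product: 25 [(2S,3S,4S)-2-G-4-[BF-CH(OH)]oxolan-3-yl]methyl pivalate (both C7' epimers), via aryllithium 24 (not isolated)
Conditions: n-BuLi, THF, −78 °C; then 12, THF, −78 °C; aq NH4Cl
Reagents that add atoms: none
Why: Bromine–lithium exchange on an electron-rich aryl bromide and 1,2-addition to the aldehyde, which is far more reactive than the hindered pivalate, form the C7'–aryl bond, and the uncontrolled carbinol centre is erased in step 19.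

Step 18
Reactants: 25 [(2S,3S,4S)-2-G-4-[BF-CH(OH)]oxolan-3-yl]methyl pivalate
Product: 26 BF-CH(OH)-[(3S,4S,5S)-5-G-4-(hydroxymethyl)oxolan-3-yl] (diol, both C7' epimers)
Conditions: iBu2AlH (excess), CH2Cl2, −78 °C; aq potassium sodium tartrate
Reagents that add atoms: none
Why: Reductive cleavage of the pivalate avoids the hydroxide or alkoxide that would strip the aryl silyl ethers, and works wherever the acyl group may sit after step 17.

Step 19
Reactants: 26 diol
Product: 27 BF-C(=O)-[(3S,4S,5S)-5-G-4-(hydroxymethyl)oxolan-3-yl] (hydroxy ketone)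
Conditions: MnO2 (activated, excess), CH2Cl2, rt
Reagents that add atoms: none
Why: MnO2 oxidises the electron-rich benzylic carbinol chemoselectively beside the saturated primary alcohol, both C7' epimers converge on one ketone, and only the C8' configuration cis to C9 can close to the hemiketal.

Step 20
Reactants: 27 hydroxy ketone
Product: 30 (7S,7'S,8S,8'S)-7-G-7'-BF-7,9':7',9-diepoxylignan core (tris-TBS ether of the target; both aryl groups endo), via cyclic hemiketal 28 (not isolated), via bicyclic oxocarbenium ion 29 (not isolated)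
Conditions: Et3SiH, BF3·OEt2, CH2Cl2, −78 °C; Et3N then aq NaHCO3 at −78 °C
Reagents that add atoms: none
Why: Reductive etherification by ionic hydrogenation, in which BF3 ionises the hemiketal 28 to the cis-fused oxocarbenium ion 29 and the silane delivers hydride to its convex face, the concave face being closed by ring A and its endo aryl group, so that H-7' ends exo and the benzofuranyl group endo (7'S) while ring B closes.

Step 21
Reactants: 30 tris-TBS ether
Product: 31 target, 4-[(1S,3aS,4S,6aS)-4-[(2S,3S)-2-(4-hydroxy-3-methoxyphenyl)-3-(hydroxymethyl)-7-methoxy-2,3-dihydro-1-benzofuran-5-yl]hexahydrofuro[3,4-c]furan-1-yl]-2-methoxyphenol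
Conditions: Bu4NF, AcOH (1:1), THF, 0 °C to rt
Reagents that add atoms: none
Why: Fluoride desilylation of the two aryl and one alkyl silyl ethers, buffered with acetic acid so that no free phenoxide can open the 4-hydroxybenzylic ethers through quinone methides and scramble C7 or C2 of ring C.

## Compound list

1 | vanillin | COc1cc(C=O)ccc1O | starting material
2 | 4-(TBS-oxy)-3-methoxybenzaldehyde | COc1cc(C=O)ccc1O[Si](C)(C)C(C)(C)C | intermediate
3 | 4-(TBS-oxy)-3-methoxybenzaldehyde dimethyl acetal | COc1cc(C(OC)OC)ccc1O[Si](C)(C)C(C)(C)C | intermediate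
4 | (S)-2,2-dimethyl-1,3-dioxolane-4-carbaldehyde | O=C[C@@H]1COC(C)(C)O1 | starting material
5 | methyl (Z)-3-[(4R)-2,2-dimethyl-1,3-dioxolan-4-yl]prop-2-enoate | COC(=O)/C=C\[C@@H]1COC(C)(C)O1 | intermediate
6 | (Z)-3-[(4R)-2,2-dimethyl-1,3-dioxolan-4-yl]prop-2-en-1-ol | OC/C=C\[C@@H]1COC(C)(C)O1 | intermediate
7 | (Z)-3-[(4R)-2,2-dimethyl-1,3-dioxolan-4-yl]prop-2-enyl pivalate | CC(C)(C)C(=O)OC/C=C\[C@@H]1COC(C)(C)O1 | intermediate
8 | (2Z,4R)-4,5-dihydroxypent-2-enyl pivalate | CC(C)(C)C(=O)OC/C=C\[C@@H](O)CO | intermediate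
9 | (4R)-2-G-4-[(Z)-3-(pivaloyloxy)prop-1-enyl]-1,3-dioxolane, both C2 epimers (acetal carbon left undefined) | COc1cc(C2OC[C@@H](/C=C\COC(=O)C(C)(C)C)O2)ccc1O[Si](C)(C)C(C)(C)C | intermediate
10 | (E)-aryl oxocarbenium ion with the (R)-carbinol oxygen bound to SnCl4 | COc1cc(/C=[O+]/C[C@H](O[Sn-](Cl)(Cl)(Cl)Cl)/C=C\COC(=O)C(C)(C)C)ccc1O[Si](C)(C)C(C)(C)C | intermediate
11 | 2-G-3-(pivaloyloxymethyl)-5-(tetrachlorostannyloxy)oxan-4-yl cation (chair; G and stannyloxy equatorial, CH2OPiv axial) | COc1cc([C@H]2OC[C@H](O[Sn-](Cl)(Cl)(Cl)Cl)[CH+][C@H]2COC(=O)C(C)(C)C)ccc1O[Si](C)(C)C(C)(C)C | intermediate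
12 | [(2S,3S,4S)-2-G-4-formyloxolan-3-yl]methyl pivalate (all-cis) | COc1cc([C@H]2OC[C@@H](C=O)[C@H]2COC(=O)C(C)(C)C)ccc1O[Si](C)(C)C(C)(C)C | intermediate
13 | 4-(TBS-oxy)-3-methoxybenzyl alcohol | COc1cc(CO)ccc1O[Si](C)(C)C(C)(C)C | intermediate
14 | 4-bromo-2-methoxyphenol | COc1cc(Br)ccc1O | starting material
15 | 4-bromo-2-iodo-6-methoxyphenol | COc1cc(Br)cc(I)c1O | intermediate
16 | 5-bromo-1-iodo-3-methoxy-2-(G-methoxy)benzene | COc1cc(Br)cc(I)c1OCc1ccc(O[Si](C)(C)C(C)(C)C)c(OC)c1 | intermediate
17 | [5-bromo-3-methoxy-2-(G-methoxy)phenyl]magnesium chloride | COc1cc(Br)cc([Mg]Cl)c1OCc1ccc(O[Si](C)(C)C(C)(C)C)c(OC)c1 | intermediate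
18 | methyl 2-[5-bromo-3-methoxy-2-(G-methoxy)phenyl]-2-oxoacetate | COC(=O)C(=O)c1cc(Br)cc(OC)c1OCc1ccc(O[Si](C)(C)C(C)(C)C)c(OC)c1 | intermediate
19 | tosylhydrazone of 18 | COC(=O)C(=NNS(=O)(=O)c1ccc(C)cc1)c1cc(Br)cc(OC)c1OCc1ccc(O[Si](C)(C)C(C)(C)C)c(OC)c1 | intermediate
20 | methyl 2-[5-bromo-3-methoxy-2-(G-methoxy)phenyl]-2-diazoacetate | COC(=O)C(=[N+]=[N-])c1cc(Br)cc(OC)c1OCc1ccc(O[Si](C)(C)C(C)(C)C)c(OC)c1 | intermediate
21 | methyl (2S,3R)-5-bromo-2-G-7-methoxy-2,3-dihydro-1-benzofuran-3-carboxylate (cis) | Brc1cc(OC)c2c(c1)[C@@H](C(=O)OC)[C@@H](c1ccc(O[Si](C)(C)C(C)(C)C)c(OC)c1)O2 | intermediate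
22 | [(2S,3S)-5-bromo-2-G-7-methoxy-2,3-dihydro-1-benzofuran-3-yl]methanol (cis) | Brc1cc(OC)c2c(c1)[C@@H](CO)[C@@H](c1ccc(O[Si](C)(C)C(C)(C)C)c(OC)c1)O2 | intermediate
23 | BF-Br | Brc1cc(OC)c2c(c1)[C@@H](CO[Si](C)(C)C(C)(C)C)[C@@H](c1ccc(O[Si](C)(C)C(C)(C)C)c(OC)c1)O2 | intermediate
24 | BF-Li | [Li]c1cc(OC)c2c(c1)[C@@H](CO[Si](C)(C)C(C)(C)C)[C@@H](c1ccc(O[Si](C)(C)C(C)(C)C)c(OC)c1)O2 | intermediate
25 | [(2S,3S,4S)-2-G-4-[BF-CH(OH)]oxolan-3-yl]methyl pivalate, both C7' epimers | COc1cc([C@H]2OC[C@@H](C(O)c3cc(OC)c4c(c3)[C@@H](CO[Si](C)(C)C(C)(C)C)[C@@H](c3ccc(O[Si](C)(C)C(C)(C)C)c(OC)c3)O4)[C@H]2COC(=O)C(C)(C)C)ccc1O[Si](C)(C)C(C)(C)C | intermediate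
26 | C9,C7'-diol, both C7' epimers | COc1cc([C@H]2OC[C@@H](C(O)c3cc(OC)c4c(c3)[C@@H](CO[Si](C)(C)C(C)(C)C)[C@@H](c3ccc(O[Si](C)(C)C(C)(C)C)c(OC)c3)O4)[C@H]2CO)ccc1O[Si](C)(C)C(C)(C)C | intermediate
27 | C7' ketone with free C9 hydroxyl group | COc1cc([C@H]2OC[C@@H](C(=O)c3cc(OC)c4c(c3)[C@@H](CO[Si](C)(C)C(C)(C)C)[C@@H](c3ccc(O[Si](C)(C)C(C)(C)C)c(OC)c3)O4)[C@H]2CO)ccc1O[Si](C)(C)C(C)(C)C | intermediate
28 | cis-fused bicyclic hemiketal at C7' (anomeric centre undefined) | COc1cc([C@H]2OC[C@@H]3[C@H]2COC3(O)c2cc(OC)c3c(c2)[C@@H](CO[Si](C)(C)C(C)(C)C)[C@@H](c2ccc(O[Si](C)(C)C(C)(C)C)c(OC)c2)O3)ccc1O[Si](C)(C)C(C)(C)C | intermediate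
29 | cis-fused bicyclic oxocarbenium ion (C7'=O+) | COc1cc([C@H]2OC[C@@H]3[C@H]2C[O+]=C3c2cc(OC)c3c(c2)[C@@H](CO[Si](C)(C)C(C)(C)C)[C@@H](c2ccc(O[Si](C)(C)C(C)(C)C)c(OC)c2)O3)ccc1O[Si](C)(C)C(C)(C)C | intermediate
30 | tris-TBS ether of the target (7S,7'S,8S,8'S; ring C 2S,3S) | COc1cc([C@H]2OC[C@@H]3[C@H]2CO[C@@H]3c2cc(OC)c3c(c2)[C@@H](CO[Si](C)(C)C(C)(C)C)[C@@H](c2ccc(O[Si](C)(C)C(C)(C)C)c(OC)c2)O3)ccc1O[Si](C)(C)C(C)(C)C | intermediate
31 | CNP0303197.1 | COc1cc([C@H]2OC[C@@H]3[C@H]2CO[C@@H]3c2cc(OC)c3c(c2)[C@@H](CO)[C@@H](c2ccc(O)c(OC)c2)O3)ccc1O | target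

## Step count and risks

Total step count: 21.
Longest linear sequence: 13 steps (steps 1, 9 and 11 to 21, from vanillin through ring C to the target). The ring A branch from 4 counts 11 steps.

**Step 8**

The silyloxy-stabilised oxocarbenium ion may be too weak an electrophile for an alkene that carries an allylic ester. Acetal scrambling, lasting capture of the cation by the ester carbonyl group, or re-ionisation of the new benzylic C7–O bond with loss of the endo configuration could then overtake the shift.

The fallback sets out from 1 and 8 and comes back at 12. It changes the design of the substrate by turning the para donor of the cation into an acceptor.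
- Vanillin 1 is acylated with allyl chloroformate and pyridine to allyl 4-formyl-2-methoxyphenyl carbonate F1.
- This more electrophilic aldehyde condenses directly with diol 8 (PPTS, toluene, reflux with water separation) to the (4R)-2-aryl-4-[(Z)-3-(pivaloyloxy)prop-1-enyl]-1,3-dioxolane carrying the allyl carbonate F2.
- The cation from F2 has about the reactivity of a benzaldehyde-derived one, the best-documented case of this rearrangement. SnCl4 in CH2Cl2 should give the all-cis carbonate-protected formyloxolane F3, whose benzylic ether is much harder to re-ionise.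
- Pd(PPh3)4 with dimedone in THF removes the allyl carbonate under neutral conditions to give the all-cis phenol aldehyde F4.
- TBSCl and imidazole return 12.

**Step 20**

BF3 may also ionise the finished endo C7–O and C7'–O bonds and the O1–C2 bond of the cis-dihydrobenzofuran. That would drain these centres towards the exo and trans series, or allow a second hydride capture with ring opening.

The fallback sets out from 27 and comes back at 30. It closes ring B at the primary carbon C9 under basic conditions, so no benzylic cation is involved.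
- The open form of 27 is sulfonylated at the primary hydroxyl group (TsCl, pyridine, 0 °C) to the C7' ketone C9 tosylate F5.
- Corey–Bakshi–Shibata reduction with the methyl oxazaborolidine of the appropriate hand and BH3·SMe2, with the aryl group acting as the large substituent, should give the (7'S)-carbinol C9 tosylate F6. A minor epimer would be separated there.
- KN(SiMe3)2 in THF (−78 to 0 °C) closes the ring by a 5-exo-tet Williamson displacement with retention at C7', giving 30.

**Step 17**

The basic aryllithium may enolise the hindered all-cis aldehyde, with loss of configuration at C8', or attack the ester.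

The fallback sets out from 12 and 24 and comes back at 26. It replaces carbonyl addition by a palladium-catalysed acylation.
- Pinnick oxidation of 12 (NaClO2, NaH2PO4, 2-methyl-2-butene, t-BuOH/H2O) gives the all-cis oxolane-3-carboxylic acid F7.
- EtSH with EDC·HCl and catalytic DMAP at 0 °C gives the S-ethyl thioester F8.
- Aryllithium 24 is transmetalated with ZnCl2 to the arylzinc chloride F9.
- Fukuyama coupling of F8 and F9 (PdCl2(PPh3)2, THF/toluene, rt) gives the C7' ketone C9 pivalate F10.
- Excess iBu2AlH at −78 °C reduces the ketone and cleaves the pivalate in one operation to the diol 26.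

## Further compounds

F1 | step 8 | allyl 4-formyl-2-methoxyphenyl carbonate | C=CCOC(=O)Oc1ccc(C=O)cc1OC
F2 | step 8 | (4R)-2-[4-(allyloxycarbonyloxy)-3-methoxyphenyl]-4-[(Z)-3-(pivaloyloxy)prop-1-enyl]-1,3-dioxolane, both C2 epimers | C=CCOC(=O)Oc1ccc(C2OC[C@@H](/C=C\COC(=O)C(C)(C)C)O2)cc1OC
F3 | step 8 | [(2S,3S,4S)-2-[4-(allyloxycarbonyloxy)-3-methoxyphenyl]-4-formyloxolan-3-yl]methyl pivalate | C=CCOC(=O)Oc1ccc([C@H]2OC[C@@H](C=O)[C@H]2COC(=O)C(C)(C)C)cc1OC
F4 | step 8 | [(2S,3S,4S)-4-formyl-2-(4-hydroxy-3-methoxyphenyl)oxolan-3-yl]methyl pivalate | COc1cc([C@H]2OC[C@@H](C=O)[C@H]2COC(=O)C(C)(C)C)ccc1O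
F5 | step 20 | C7' ketone C9 tosylate | COc1cc([C@H]2OC[C@@H](C(=O)c3cc(OC)c4c(c3)[C@@H](CO[Si](C)(C)C(C)(C)C)[C@@H](c3ccc(O[Si](C)(C)C(C)(C)C)c(OC)c3)O4)[C@H]2COS(=O)(=O)c2ccc(C)cc2)ccc1O[Si](C)(C)C(C)(C)C
F6 | step 20 | (7'S)-carbinol C9 tosylate | COc1cc([C@H]2OC[C@@H]([C@H](O)c3cc(OC)c4c(c3)[C@@H](CO[Si](C)(C)C(C)(C)C)[C@@H](c3ccc(O[Si](C)(C)C(C)(C)C)c(OC)c3)O4)[C@H]2COS(=O)(=O)c2ccc(C)cc2)ccc1O[Si](C)(C)C(C)(C)C
F7 | step 17 | (3S,4S,5S)-5-G-4-(pivaloyloxymethyl)oxolane-3-carboxylic acid | COc1cc([C@H]2OC[C@@H](C(=O)O)[C@H]2COC(=O)C(C)(C)C)ccc1O[Si](C)(C)C(C)(C)C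
F8 | step 17 | S-ethyl (3S,4S,5S)-5-G-4-(pivaloyloxymethyl)oxolane-3-carbothioate | COc1cc([C@H]2OC[C@@H](C(=O)SCC)[C@H]2COC(=O)C(C)(C)C)ccc1O[Si](C)(C)C(C)(C)C
F9 | step 17 | BF-ZnCl | Cl[Zn]c1cc(OC)c2c(c1)[C@@H](CO[Si](C)(C)C(C)(C)C)[C@@H](c1ccc(O[Si](C)(C)C(C)(C)C)c(OC)c1)O2
F10 | step 17 | C7' ketone C9 pivalate | COc1cc([C@H]2OC[C@@H](C(=O)c3cc(OC)c4c(c3)[C@@H](CO[Si](C)(C)C(C)(C)C)[C@@H](c3ccc(O[Si](C)(C)C(C)(C)C)c(OC)c3)O4)[C@H]2COC(=O)C(C)(C)C)ccc1O[Si](C)(C)C(C)(C)C
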